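In the quinone ring (C1=O, C2-methyl, C3-henicosyl, C4=O, C5-methoxy, C6-H) the oxygens on C1 and C5 are meta across C6-H: a resorcinol monomethyl ether with C4=O still missing. The route rests on cutting this ring into a four-carbon half (C1–C4, both alkyl groups in place) and a two-carbon half (C5, C6, the methoxy group). A Danheiser benzannulation, a four-stage pericyclic cascade, joins 3-henicosyl-4-methylcyclobutenone and methoxyacetylene in one operation to the phenol; oxidation at the free para carbon C4 then gives the quinone. The precursor, a strained cyclobutenone plus a volatile ynol ether, carries no six-membered ring.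

Key step: step 4

Assumption: 1-bromohenicosane is taken as a catalogue chemical; the target is achiral, so the only stereocentres (C4 of the cyclobutenones, C6 of the dienone) are transient and are carried racemic.

Step 1
Reactants: 1 propanoyl chloride; 2 ethoxyacetylene (ethoxyethyne)
Product: 4 3-ethoxy-4-methylcyclobut-2-en-1-one (racemic), via methylketene 3 (not isolated)
Conditions: Et3N, Et2O, 0 °C to rt, 1 added slowly to excess 2
Reagents that add atoms: none
Why: Dehydrochlorination of 1 gives methylketene 3, which is captured in a ketene–ynol ether [2+2] cycloaddition in which the nucleophilic CH terminus of 2 bonds to the ketene carbonyl carbon, so the ethoxy group ends on C3 and the methyl on C4 (racemic, erased in step 4).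

Step 2
Reactants: 4 3-ethoxy-4-methylcyclobut-2-en-1-one; 5 1-bromohenicosane
Product: 8 3-henicosyl-4-methylcyclobut-2-en-1-one (racemic), via Grignard reagent 6 (not isolated), via tertiary cyclobutenol 7 (not isolated)
Conditions: Mg, THF, 45 °C; then 4, THF, 0 °C; then 1 M HCl, 0 °C to rt
Reagents that add atoms: water, O
Why: Grignard 1,2-addition to the vinylogous ester carbonyl and acid hydrolysis of the enol ether with loss of water (Stork–Danheiser carbonyl transposition) should place the chain on C3; because C4 is bonded to both C1 and C3, an addition–elimination at C3 would give the same constitution.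

Step 3
Reactants: 9 chloroacetaldehyde dimethyl acetal (2-chloro-1,1-dimethoxyethane)
Product: 12 methoxyacetylene (methoxyethyne), via 2-chloro-1-methoxyethene 10 (not isolated), via sodium methoxyethynide 11 (not isolated)
Conditions: NaNH2 (3 equiv), liquid NH3, −33 °C; then cold aqueous NaCl, −70 °C; distilled into a −78 °C trap
Reagents that add atoms: none
Why: Twofold base-induced β-elimination (methanol, then hydrogen chloride) and deprotonation should give the involatile acetylide 11, from which the aqueous quench releases the ynol ether (bp 23 °C); this is the standard alkoxyacetylene synthesis from a chloroacetal.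

Step 4
Reactants: 8 3-henicosyl-4-methylcyclobut-2-en-1-one; 12 methoxyacetylene
Product: 17 3-henicosyl-5-methoxy-2-methylphenol, via vinylketene 13 (not isolated), via alkenylcyclobutenone 14 (not isolated), via dienylketene 15 (not isolated), via cyclohexadienone 16 (not isolated)
Conditions: 12 (3 equiv), toluene, sealed tube, 80 °C then 110 °C; then K2CO3, MeOH, rt
Reagents that add atoms: none
Why: Conrotatory 4π ring opening of 8 with the C4 methyl turning outward gives vinylketene 13, whose ketene carbon is attacked by the nucleophilic CH terminus of 12 in a regiospecific [2+2] cycloaddition to 14; reversible 4π opening of 14 gives dienylketene 15, which is drained by 6π electrocyclisation to 16 and tautomerises to phenol 17. The closest known reaction type is the Danheiser benzannulation of cyclobutenones with alkoxyalkynes, applied here to a 4-substituted cyclobutenone. The six-membered ring is closed by thermal disrotatory 6π electrocyclisation (bond C1–C2 of 17) after bonds C1–C6 and C4–C5 are made in the [2+2] step, the four-membered ring of 14 being a temporary ring that the cascade opens itself. No stereocentre is set: C4 of 8 and C6 of 16 become aromatic carbons. Only regiocontrol is needed, and the polarity match between ketene carbon and ynol ether β-carbon places the methoxy group meta to the hydroxyl across C6–H, while methyl and henicosyl keep the adjacency fixed in 8.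

Step 5
Reactants: 17 3-henicosyl-5-methoxy-2-methylphenol
Product: 18 3-henicosyl-5-methoxy-2-methylcyclohexa-2,5-diene-1,4-dione (CNP0104330.0, the target)
Conditions: Fremy's salt (KSO3)2NO (2.5 equiv), KH2PO4, Aliquat 336, CH2Cl2/H2O, rt
Reagents that add atoms: potassium nitrosodisulfonate (Fremy's salt), [K+].[K+].[O]N(S(=O)(=O)[O-])S(=O)(=O)[O-]
Why: Teuber oxidation, in which hydrogen abstraction from the phenol O–H and oxygen transfer from a second nitroxyl radical to the only free para carbon (C4, activated by the ortho methoxy group) should give the 1,4-quinone, attack at the ortho carbon C6 being the lesser pathway for a phenol with an open para position.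

Compound list
1 | propanoyl chloride | CCC(=O)Cl | starting material
2 | ethoxyacetylene (ethoxyethyne) | CCOC#C | starting material
3 | methylketene (prop-1-en-1-one) | CC=C=O | intermediate
4 | 3-ethoxy-4-methylcyclobut-2-en-1-one, racemic | CCOC1=CC(=O)C1C | intermediate
5 | 1-bromohenicosane | CCCCCCCCCCCCCCCCCCCCCBr | starting material
6 | henicosylmagnesium bromide | CCCCCCCCCCCCCCCCCCCCC[Mg]Br | intermediate
7 | 3-ethoxy-1-henicosyl-4-methylcyclobut-2-en-1-ol, racemic diastereomer mixture (formed as its bromomagnesium alkoxide) | CCCCCCCCCCCCCCCCCCCCCC1(O)C=C(OCC)C1C | intermediate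
8 | 3-henicosyl-4-methylcyclobut-2-en-1-one, racemic | CCCCCCCCCCCCCCCCCCCCCC1=CC(=O)C1C | intermediate
9 | chloroacetaldehyde dimethyl acetal (2-chloro-1,1-dimethoxyethane) | COC(CCl)OC | starting material
10 | 2-chloro-1-methoxyethene, E/Z mixture | COC=CCl | intermediate
11 | sodium methoxyethynide | COC#[C-].[Na+] | intermediate
12 | methoxyacetylene (methoxyethyne) | COC#C | intermediate
13 | (3E)-3-henicosylpenta-1,3-dien-1-one (vinylketene) | C/C=C(/C=C=O)CCCCCCCCCCCCCCCCCCCCC | intermediate
14 | 3-methoxy-4-[(2E)-tetracos-2-en-3-yl]cyclobut-2-en-1-one, racemic | C/C=C(/C1C(=O)C=C1OC)CCCCCCCCCCCCCCCCCCCCC | intermediate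
15 | (3E,5E)-5-henicosyl-3-methoxyhepta-1,3,5-trien-1-one (dienylketene) | C/C=C(/C=C(\C=C=O)OC)CCCCCCCCCCCCCCCCCCCCC | intermediate
16 | 5-henicosyl-3-methoxy-6-methylcyclohexa-2,4-dien-1-one, racemic | CCCCCCCCCCCCCCCCCCCCCC1=CC(OC)=CC(=O)C1C | intermediate
17 | 3-henicosyl-5-methoxy-2-methylphenol | CCCCCCCCCCCCCCCCCCCCCc1cc(OC)cc(O)c1C | intermediate
18 | 3-henicosyl-5-methoxy-2-methylcyclohexa-2,5-diene-1,4-dione | CCCCCCCCCCCCCCCCCCCCCC1=C(C)C(=O)C=C(OC)C1=O | target

Total step count: 5. Longest linear sequence: 4 steps (1, 2, 4, 5); step 3 is a one-step side branch.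

Steps most likely to fail

1. Step 4. The ynol ether may oligomerise faster than it captures the vinylketene, or the cascade may stall at the alkenylcyclobutenone when ring opening turns the alkenyl arm outward and no 6π closure follows. The fallback is a Moore-type ring expansion of a squarate-derived cyclobutenone; it sets out from 6 and comes back at 18. 1,1-Dibromoprop-1-ene F1 is made from acetaldehyde (CBr4, PPh3, CH2Cl2, Ramirez olefination). Grignard reagent 6 is transmetalated with ZnBr2 to henicosylzinc bromide F2 and coupled with F1 under Pd(DPEphos)Cl2 catalysis (trans-selective Negishi mono-alkylation) to give (Z)-3-bromotetracos-2-ene F3. Bromine–lithium exchange (t-BuLi, THF, −78 °C) should give (E)-tetracos-2-en-3-yllithium F4. Dimethyl squarate is reduced with LiAlH(OtBu)3 to 4-hydroxy-2,3-dimethoxycyclobut-2-en-1-one F5, which loses methanol with HCl to give 3-methoxycyclobut-3-ene-1,2-dione F6. F4 should add to the more electrophilic carbonyl of F6 (the one next to the methoxy-bearing carbon) to give 4-hydroxy-3-methoxy-4-[(2Z)-tetracos-2-en-3-yl]cyclobut-2-en-1-one F7. Heating F7 in p-xylene (4π opening with the hydroxyl outward, 6π electrocyclisation, enolisation) should give 3-henicosyl-5-methoxy-2-methylbenzene-1,4-diol F8, and Ag2O oxidation gives 18.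

2. Step 1. The unstabilised monoalkylketene may dimerise or be diverted by the amine before the ynol ether traps it. The fallback uses a halogen-activated ketene and removes the halogen afterwards; it sets out from 2 and comes back at 4. Chloro(methyl)ketene F9, generated from 2-chloropropanoyl chloride and Et3N in Et2O, is more electrophilic and should be captured by 2 to give 4-chloro-3-ethoxy-4-methylcyclobut-2-en-1-one F10. Reductive dechlorination (Zn dust, AcOH, TMEDA, EtOH, 0 °C) then gives 4.

3. Step 2. Magnesium insertion into the long-chain bromide may be eroded by Wurtz coupling, the basic organometallic may open the strained ring, or the acid unmasking may degrade the cyclobutenone. The fallback brings the chain in on an alkyne and builds the four-membered ring around it; it sets out from 5 and comes back at 8. 5 is alkynylated with lithium acetylide–ethylenediamine complex (DMSO, rt) to tricos-1-yne F11. N,N-Dimethylprop-1-en-1-ylideneammonium triflate F12, generated from N,N-dimethylpropanamide, Tf2O and 2,4,6-collidine in 1,2-dichloroethane at reflux, should undergo Ghosez keteniminium–alkyne [2+2] cycloaddition with F11, the terminal alkyne carbon bonding to the iminium carbon, to give (3-henicosyl-4-methylcyclobut-2-en-1-ylidene)dimethylammonium triflate F13. Hydrolysis with aqueous NaHCO3 gives 8.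

Further compounds
F1 | step 4 | 1,1-dibromoprop-1-ene | CC=C(Br)Br
F2 | step 4 | henicosylzinc bromide | CCCCCCCCCCCCCCCCCCCCC[Zn]Br
F3 | step 4 | (Z)-3-bromotetracos-2-ene | C/C=C(\Br)CCCCCCCCCCCCCCCCCCCCC
F4 | step 4 | (E)-tetracos-2-en-3-yllithium | C/C=C(\[Li])CCCCCCCCCCCCCCCCCCCCC
F5 | step 4 | 4-hydroxy-2,3-dimethoxycyclobut-2-en-1-one, racemic | COC1=C(OC)C(=O)C1O
F6 | step 4 | 3-methoxycyclobut-3-ene-1,2-dione | COC1=CC(=O)C1=O
F7 | step 4 | 4-hydroxy-3-methoxy-4-[(2Z)-tetracos-2-en-3-yl]cyclobut-2-en-1-one, racemic | C/C=C(\C1(O)C(OC)=CC1=O)CCCCCCCCCCCCCCCCCCCCC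
F8 | step 4 | 3-henicosyl-5-methoxy-2-methylbenzene-1,4-diol | CCCCCCCCCCCCCCCCCCCCCc1c(C)c(O)cc(OC)c1O
F9 | step 1 | chloro(methyl)ketene (2-chloroprop-1-en-1-one) | CC(Cl)=C=O
F10 | step 1 | 4-chloro-3-ethoxy-4-methylcyclobut-2-en-1-one, racemic | CCOC1=CC(=O)C1(C)Cl
F11 | step 2 | tricos-1-yne | CCCCCCCCCCCCCCCCCCCCCC#C
F12 | step 2 | N,N-dimethylprop-1-en-1-ylideneammonium triflate | CC=C=[N+](C)C.[O-]S(=O)(=O)C(F)(F)F
F13 | step 2 | (3-henicosyl-4-methylcyclobut-2-en-1-ylidene)dimethylammonium triflate, racemic | CCCCCCCCCCCCCCCCCCCCCC1=CC(=[N+](C)C)C1C.[O-]S(=O)(=O)C(F)(F)F
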